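**Retrosynthetic overview**
- The oxirane is added last to the C3=C4 alkene by a reagent-controlled epoxidation (C–O).
- The key bond is C10–O: Markovnikov hydration of a C10=C14 methylene, relayed through the C8 veratrate so that the new hydroxyl is cis to the ester (new method).
- The C8 ester comes from a ketone by hydride delivery trans to the C7 isopropyl group and acylation in the same flask.
- The seven-membered ring is closed second, by intramolecular acylation of an allylsilane (C8–C9); C7 and C5 come from an Evans Michael addition, and the C3=C4–CH3 unit from an enol triflate.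
- The five-membered ring is bought as cyclopent-2-en-1-one; C1 is set by a copper-catalysed asymmetric conjugate addition with Mannich trapping.

Assumption: compound 8 is bought (a bulk oxazolidinone intermediate); bicyclic compounds carry guaiane numbering (C1/C5 ring fusion, C2–C4 in the five-membered ring with C15 on C4, C6–C10 in the seven-membered ring with isopropyl on C7, oxygen on C8, C14 on C10); β is the face of H5, α the face of H1.

**Step 1**
Reactants: 1 cyclopent-2-en-1-one; 2 (2-bromoprop-2-en-1-yl)trimethylsilane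
Product: 7 (R)-2-methylidene-3-[3-(trimethylsilyl)prop-1-en-2-yl]cyclopentan-1-one, via Grignard reagent 3 (not isolated), via magnesium enolate 4 (not isolated), via Mannich base 5 (not isolated), via ammonium iodide 6 (not isolated)
Conditions: 2, Mg, THF, 23 °C; CuBr·SMe2 (5 mol %), (Rp)-1-[(R)-α-(dimethylamino)-2-(diphenylphosphino)benzyl]-2-(diphenylphosphino)ferrocene (6 mol %), 1, t-BuOMe, −78 °C; CH2=NMe2+ I−, −78 → 0 °C; MeI, 23 °C; aq NaHCO3, CH2Cl2
Reagents that add atoms: N,N-dimethylmethyleneiminium iodide (Eschenmoser's salt), C=[N+](C)C.[I-]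
Why: Copper-catalysed asymmetric conjugate addition of the alkenyl Grignard reagent sets C1 as R by ligand-controlled face selection (the ligand antipode that gives R is used), the magnesium enolate is trapped at C5 by the iminium salt (Mannich reaction), and quaternisation followed by base elimination unveils the exocyclic enone, so the C5 centre of the Mannich base does not matter.

**Step 2**
Reactants: 7 (R)-2-methylidene-3-[3-(trimethylsilyl)prop-1-en-2-yl]cyclopentan-1-one; 8 (R)-4-benzyl-3-(3-methylbutanoyl)oxazolidin-2-one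
Product: 12 (R)-4-benzyl-3-[(R)-3-methyl-2-({(1S,5R)-2-oxo-5-[3-(trimethylsilyl)prop-1-en-2-yl]cyclopentyl}methyl)butanoyl]oxazolidin-2-one, via titanium enolate 9 (not isolated), via adduct titanium enolate 10 (not isolated), via cis ketone 11 (not isolated)
Conditions: 8, TiCl4, i-Pr2NEt, CH2Cl2, 0 °C; 7, −78 → −40 °C; aq NH4Cl; then 1,8-diazabicyclo[5.4.0]undec-7-ene (10 mol %), CH2Cl2, 23 °C
Reagents that add atoms: none
Why: Evans asymmetric Michael addition, in which the chelated Z-titanium enolate of the (R)-benzyl oxazolidinone attacks the exocyclic enone terminus on the face away from the benzyl group and sets C7 as R, after which base equilibration puts the C5 side chain trans to the C1 substituent (the more stable trans-2,3-disubstituted cyclopentanone), and material from any minor C1 antipode is removed as a diastereomer.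

**Step 3**
Reactants: 12 (R)-4-benzyl-3-[(R)-3-methyl-2-({(1S,5R)-2-oxo-5-[3-(trimethylsilyl)prop-1-en-2-yl]cyclopentyl}methyl)butanoyl]oxazolidin-2-one
Product: 14 (4R,5S)-5-{(R)-2-[(R)-4-benzyl-2-oxooxazolidine-3-carbonyl]-3-methylbutyl}-4-[3-(trimethylsilyl)prop-1-en-2-yl]cyclopent-1-en-1-yl trifluoromethanesulfonate, via lithium enolate 13 (not isolated)
Conditions: LiN(i-Pr)2, THF, −78 °C; N-(5-chloropyridin-2-yl)bis(trifluoromethanesulfonyl)imide (Comins' reagent), −78 → −40 °C
Reagents that add atoms: Comins' reagent, O=S(=O)(N(c1ccc(Cl)cn1)S(=O)(=O)C(F)(F)F)C(F)(F)F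
Why: Kinetic deprotonation at the unhindered C3 methylene (not the C5 methine or the A(1,3)-shielded imide α-hydrogen) and O-sulfonylation of the enolate give the C3=C4 enol triflate regioselectively without touching a stereocentre (kinetic enolate trapping).

**Step 4**
Reactants: 14 (4R,5S)-5-{(R)-2-[(R)-4-benzyl-2-oxooxazolidine-3-carbonyl]-3-methylbutyl}-4-[3-(trimethylsilyl)prop-1-en-2-yl]cyclopent-1-en-1-yl trifluoromethanesulfonate
Product: 15 (R)-4-benzyl-3-[(R)-3-methyl-2-({(1S,5R)-2-methyl-5-[3-(trimethylsilyl)prop-1-en-2-yl]cyclopent-2-en-1-yl}methyl)butanoyl]oxazolidin-2-one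
Conditions: ZnMe2, Pd(PPh3)4 (5 mol %), THF, 50 °C
Reagents that add atoms: dimethylzinc, C[Zn]C
Why: Negishi cross-coupling replaces the triflate by methyl (C15) with the double bond held at C3=C4, and the imide, the allylsilane and all stereocentres are inert to ZnMe2.

**Step 5**
Reactants: 15 (R)-4-benzyl-3-[(R)-3-methyl-2-({(1S,5R)-2-methyl-5-[3-(trimethylsilyl)prop-1-en-2-yl]cyclopent-2-en-1-yl}methyl)butanoyl]oxazolidin-2-one
Product: 17 (R)-3-methyl-2-({(1S,5R)-2-methyl-5-[3-(trimethylsilyl)prop-1-en-2-yl]cyclopent-2-en-1-yl}methyl)butanoic acid, via lithium peroxycarboxylate 16 (not isolated)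
Conditions: LiOH, H2O2, THF/H2O, 0 °C; aq Na2SO3; HCl to pH 3
Reagents that add atoms: hydrogen peroxide, OO
Why: Evans hydroperoxide cleavage, in which the hydroperoxide anion attacks only the exocyclic imide carbonyl and frees the acid without epimerising C7, while sulfite reduces the percarboxylate before acidification so that neither alkene is epoxidised.

**Step 6**
Reactants: 17 (R)-3-methyl-2-({(1S,5R)-2-methyl-5-[3-(trimethylsilyl)prop-1-en-2-yl]cyclopent-2-en-1-yl}methyl)butanoic acid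
Product: 19 (1R,5S,7R)-guaia-3,10(14)-dien-8-one, via acid chloride 18 (not isolated)
Conditions: Me2C=C(Cl)NMe2, CH2Cl2, 0 → 23 °C; then TiCl4, CH2Cl2 (0.01 M), −78 °C; aq NaHCO3
Reagents that add atoms: none
Why: Intramolecular Friedel–Crafts-type acylation of the allylsilane (Sakurai-type), in which the activated acyl chloride is attacked by the alkene terminus C9 and loss of the silyl group closes the seven-membered ring with the double bond placed at C10=C14; the allylsilane is far more nucleophilic than the C3=C4 alkene, the low temperature prevents conjugation and C7 epimerisation, and no new stereocentre forms.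

**Step 7**
Reactants: 19 (1R,5S,7R)-guaia-3,10(14)-dien-8-one; 20 3,4-dimethoxybenzoyl chloride
Product: 22 (1R,5S,7R,8R)-guaia-3,10(14)-dien-8-yl 3,4-dimethoxybenzoate, via lithium alkoxide 21 (not isolated)
Conditions: LiBH(s-Bu)3, THF, −78 °C; then 20, 4-(dimethylamino)pyridine (20 mol %), −78 → 23 °C
Reagents that add atoms: none
Why: Diastereoselective ketone reduction, in which the bulky hydride attacks C8 from the α face away from the neighbouring β-isopropyl group (as menthone gives neomenthol) to give the 8β-alkoxide cis to the isopropyl group, which is acylated in the same flask with retention (nucleophilic acyl substitution).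

**Step 8**
Reactants: 22 (1R,5S,7R,8R)-guaia-3,10(14)-dien-8-yl 3,4-dimethoxybenzoate
Product: 25 (1R,5S,7R,8R,10S)-10-hydroxyguai-3-en-8-yl 3,4-dimethoxybenzoate, via dioxanylium salt 23 (not isolated), via hemiorthoester 24 (not isolated)
Conditions: Co(C36H52N2O2) (5 mol %; the divalent cobalt complex of (R,R)-N,N'-bis(3,5-di-tert-butylsalicylidene)cyclohexane-1,2-diamine), N-fluoro-2,4,6-trimethylpyridinium tetrafluoroborate (1.5 equiv), PhSiH3 (1.2 equiv), PhCF3, 0 °C; then H2O, NaHCO3, 23 °C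
Reagents that add atoms: water, O
Why: Proposed new method: a cobalt hydride formed from the fluoride-oxidised salen complex and the silane transfers a hydrogen atom to C14 of the 1,1-disubstituted alkene (faster than to the trisubstituted C3=C4 alkene), the tertiary C10 radical is captured by cobalt and oxidised to a cation-like alkylcobalt, and the carbonyl oxygen of the 8β-veratrate, which can only reach C10 from the β face, displaces cobalt to give a cis-bridged 2-aryl-1,3-dioxan-2-ylium ion that water opens at the acyl carbon, the hemiorthoester collapsing with the acyl group on the less hindered secondary C8 oxygen, so the C10–O bond and the 10S centre (hydroxyl cis to the ester) are set by the tether; the closest known reaction types are cobalt–salen hydrogen-atom-transfer/radical-polar-crossover intramolecular hydroalkoxylation and hydroacyloxylation of alkenes and the Woodward–Prévost hydrolysis of acyloxonium ions.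

**Step 9**
Reactants: 25 (1R,5S,7R,8R,10S)-10-hydroxyguai-3-en-8-yl 3,4-dimethoxybenzoate
Product: 26 (1R,3R,4S,5S,7R,8R,10S)-3,4-epoxy-10-hydroxyguaian-8-yl 3,4-dimethoxybenzoate
Conditions: 1,2:4,5-di-O-isopropylidene-β-D-erythro-2,3-hexodiulo-2,6-pyranose (Shi ketone, 30 mol %), KHSO5 (as 2KHSO5·KHSO4·K2SO4), K2CO3, Bu4NHSO4, MeCN/CH2(OMe)2/H2O, pH 10.5, 0 °C
Reagents that add atoms: potassium peroxymonosulfate, [K+].[O-]S(=O)(=O)OO
Why: Shi asymmetric epoxidation, in which the chiral dioxirane delivers oxygen through a spiro transition state to the alkene face that for this trisubstituted pattern (the sense that gives (R,R)-1-phenylcyclohexene oxide) is the α face, setting 3R,4S under reagent control against the small substrate bias, while the basic buffer protects the ester and the acid-sensitive epoxy alcohol.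

**Compound list**
1 | cyclopent-2-en-1-one | O=C1C=CCC1 | starting material
2 | (2-bromoprop-2-en-1-yl)trimethylsilane | C=C(Br)C[Si](C)(C)C | starting material
3 | bromo[3-(trimethylsilyl)prop-1-en-2-yl]magnesium | C=C([Mg]Br)C[Si](C)(C)C | intermediate
4 | bromomagnesium (R)-3-[3-(trimethylsilyl)prop-1-en-2-yl]cyclopent-1-en-1-olate | C=C(C[Si](C)(C)C)[C@@H]1CCC(O[Mg]Br)=C1 | intermediate
5 | (2R,3R)-2-[(dimethylamino)methyl]-3-[3-(trimethylsilyl)prop-1-en-2-yl]cyclopentan-1-one | CN(C)C[C@@H]1C(=O)CC[C@H]1C(=C)C[Si](C)(C)C | intermediate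
6 | N,N,N-trimethyl-1-{(1R,5R)-2-oxo-5-[3-(trimethylsilyl)prop-1-en-2-yl]cyclopentyl}methanaminium iodide | C[N+](C)(C)C[C@@H]1C(=O)CC[C@H]1C(=C)C[Si](C)(C)C.[I-] | intermediate
7 | (R)-2-methylidene-3-[3-(trimethylsilyl)prop-1-en-2-yl]cyclopentan-1-one | C=C1C(=O)CC[C@H]1C(=C)C[Si](C)(C)C | intermediate
8 | (R)-4-benzyl-3-(3-methylbutanoyl)oxazolidin-2-one | CC(C)CC(=O)N1[C@H](Cc2ccccc2)COC1=O | starting material
9 | trichlorotitanium (Z)-enolate of 8, (Z)-trichloro({1-[(R)-4-benzyl-2-oxooxazolidin-3-yl]-3-methylbut-1-en-1-yl}oxy)titanium | CC(C)/C=C(\O[Ti](Cl)(Cl)Cl)N1[C@H](Cc2ccccc2)COC1=O | intermediate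
10 | trichlorotitanium enolate of the Michael adduct, (R)-4-benzyl-3-[(R)-3-methyl-2-({(R)-5-[3-(trimethylsilyl)prop-1-en-2-yl]-2-[(trichlorotitanio)oxy]cyclopent-1-en-1-yl}methyl)butanoyl]oxazolidin-2-one | O=C([C@@H](C(C)C)CC1=C(O[Ti](Cl)(Cl)Cl)CC[C@H]1C(=C)C[Si](C)(C)C)N2[C@H](Cc3ccccc3)COC2=O | intermediate
11 | (R)-4-benzyl-3-[(R)-3-methyl-2-({(1R,5R)-2-oxo-5-[3-(trimethylsilyl)prop-1-en-2-yl]cyclopentyl}methyl)butanoyl]oxazolidin-2-one (cis ketone) | O=C([C@@H](C(C)C)C[C@H]1C(=O)CC[C@H]1C(=C)C[Si](C)(C)C)N2[C@H](Cc3ccccc3)COC2=O | intermediate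
12 | (R)-4-benzyl-3-[(R)-3-methyl-2-({(1S,5R)-2-oxo-5-[3-(trimethylsilyl)prop-1-en-2-yl]cyclopentyl}methyl)butanoyl]oxazolidin-2-one (trans ketone) | O=C([C@@H](C(C)C)C[C@@H]1C(=O)CC[C@H]1C(=C)C[Si](C)(C)C)N2[C@H](Cc3ccccc3)COC2=O | intermediate
13 | lithium (4R,5S)-5-{(R)-2-[(R)-4-benzyl-2-oxooxazolidine-3-carbonyl]-3-methylbutyl}-4-[3-(trimethylsilyl)prop-1-en-2-yl]cyclopent-1-en-1-olate | O=C([C@@H](C(C)C)C[C@@H]1C(O[Li])=CC[C@H]1C(=C)C[Si](C)(C)C)N2[C@H](Cc3ccccc3)COC2=O | intermediate
14 | (4R,5S)-5-{(R)-2-[(R)-4-benzyl-2-oxooxazolidine-3-carbonyl]-3-methylbutyl}-4-[3-(trimethylsilyl)prop-1-en-2-yl]cyclopent-1-en-1-yl trifluoromethanesulfonate | O=C([C@@H](C(C)C)C[C@@H]1C(OS(=O)(=O)C(F)(F)F)=CC[C@H]1C(=C)C[Si](C)(C)C)N2[C@H](Cc3ccccc3)COC2=O | intermediate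
15 | (R)-4-benzyl-3-[(R)-3-methyl-2-({(1S,5R)-2-methyl-5-[3-(trimethylsilyl)prop-1-en-2-yl]cyclopent-2-en-1-yl}methyl)butanoyl]oxazolidin-2-one | O=C([C@@H](C(C)C)C[C@@H]1C(C)=CC[C@H]1C(=C)C[Si](C)(C)C)N2[C@H](Cc3ccccc3)COC2=O | intermediate
16 | lithium (R)-3-methyl-2-({(1S,5R)-2-methyl-5-[3-(trimethylsilyl)prop-1-en-2-yl]cyclopent-2-en-1-yl}methyl)butaneperoxoate | [Li]OOC(=O)[C@@H](C(C)C)C[C@@H]1C(C)=CC[C@H]1C(=C)C[Si](C)(C)C | intermediate
17 | (R)-3-methyl-2-({(1S,5R)-2-methyl-5-[3-(trimethylsilyl)prop-1-en-2-yl]cyclopent-2-en-1-yl}methyl)butanoic acid | OC(=O)[C@@H](C(C)C)C[C@@H]1C(C)=CC[C@H]1C(=C)C[Si](C)(C)C | intermediate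
18 | (R)-3-methyl-2-({(1S,5R)-2-methyl-5-[3-(trimethylsilyl)prop-1-en-2-yl]cyclopent-2-en-1-yl}methyl)butanoyl chloride | ClC(=O)[C@@H](C(C)C)C[C@@H]1C(C)=CC[C@H]1C(=C)C[Si](C)(C)C | intermediate
19 | (1R,5S,7R)-guaia-3,10(14)-dien-8-one | O=C1CC(=C)[C@@H]2CC=C(C)[C@H]2C[C@@H]1C(C)C | intermediate
20 | 3,4-dimethoxybenzoyl chloride | COc1ccc(C(Cl)=O)cc1OC | starting material
21 | lithium (1R,5S,7R,8R)-guaia-3,10(14)-dien-8-olate | [Li]O[C@@H]1CC(=C)[C@@H]2CC=C(C)[C@H]2C[C@@H]1C(C)C | intermediate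
22 | (1R,5S,7R,8R)-guaia-3,10(14)-dien-8-yl 3,4-dimethoxybenzoate | COc1ccc(C(=O)O[C@@H]2CC(=C)[C@@H]3CC=C(C)[C@H]3C[C@@H]2C(C)C)cc1OC | intermediate
23 | 2-(3,4-dimethoxyphenyl)-1,3-dioxan-2-ylium tetrafluoroborate bridging O8 and O10 of (1R,5S,7R,8R,10S)-guai-3-ene-8,10-diol | COc1ccc(C2=[O+][C@@]3(C)C[C@@H](O2)[C@@H](C(C)C)C[C@@H]4C(C)=CC[C@@H]34)cc1OC.F[B-](F)(F)F | intermediate
24 | 2-(3,4-dimethoxyphenyl)-2-hydroxy-1,3-dioxane bridging O8 and O10 of (1R,5S,7R,8R,10S)-guai-3-ene-8,10-diol (hemiorthoester) | COc1ccc(C2(O)O[C@@]3(C)C[C@@H](O2)[C@@H](C(C)C)C[C@@H]4C(C)=CC[C@@H]34)cc1OC | intermediate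
25 | (1R,5S,7R,8R,10S)-10-hydroxyguai-3-en-8-yl 3,4-dimethoxybenzoate | COc1ccc(C(=O)O[C@@H]2C[C@](C)(O)[C@@H]3CC=C(C)[C@H]3C[C@@H]2C(C)C)cc1OC | intermediate
26 | (1R,3R,4S,5S,7R,8R,10S)-3,4-epoxy-10-hydroxyguaian-8-yl 3,4-dimethoxybenzoate | COc1ccc(C(=O)O[C@@H]2C[C@](C)(O)[C@@H]3C[C@H]4O[C@@]4(C)[C@H]3C[C@@H]2C(C)C)cc1OC | target

**Step count and risks**
Total: 9 steps. Longest linear sequence: 9 steps from 1 (2, 8 and 20 are bought).

Steps most likely to fail:

Step 8 (the new method). The C10 cation could lose a proton, pick up fluoride, or the cobalt hydride could attack the C3=C4 alkene. The fallback uses known chemistry, sets out from 19 and comes back at 25. LiBH(s-Bu)3 reduction of 19 with aqueous work-up gives the homoallylic alcohol (1R,5S,7R,8R)-guaia-3,10(14)-dien-8-ol F3. VO(acac)2 with t-BuOOH then epoxidises the C10=C14 alkene on the face of the directing 8β-hydroxyl to give the 10,14-epoxide F4. LiAlH4 opens this epoxide at the primary C14 to give the 8β,10β-diol F5. Acylation of F5 with 20 and 4-(dimethylamino)pyridine takes place only at the secondary hydroxyl and gives 25.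

Step 2. The titanium Lewis acid could trigger an intramolecular Sakurai closure of the allylsilane onto the enone of 7, and the hindered isovaleryl enolate may add slowly. The fallback replaces the Lewis-acid Michael addition by an enolate alkylation; it sets out from 7 and 8 and comes back at 12. Me3SiBr adds 1,4 to 7 (CH2Cl2, −78 °C) to give the bromomethyl silyl enol ether F1. The sodium enolate of 8 (NaN(SiMe3)2, THF, −78 °C) is alkylated by this allylic bromide to give the silyl enol ether adduct F2. Citric acid in methanol followed by a catalytic amount of 1,8-diazabicyclo[5.4.0]undec-7-ene gives 12.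

Step 9. The catalyst has to override the substrate, whose C6 methylene sits on the α face, so the α:β ratio may be poor. The fallback inverts the epoxide made under substrate control; it sets out from 25 and comes back at 26. 3-Chloroperbenzoic acid with NaHCO3 gives the 3β,4β-epoxide F6. Dilute HClO4 in aqueous THF opens it at the tertiary C4 with inversion to the 3β,4α,10β-triol 8-ester F7. Methanesulfonyl chloride in pyridine sulfonylates only the secondary 3β-hydroxyl to give the mesylate F8. NaH in THF closes the 4α-alkoxide onto C3 with inversion to give 26.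

**Further compounds**
F1 | step 2 | (S)-{[2-(bromomethyl)-3-[3-(trimethylsilyl)prop-1-en-2-yl]cyclopent-1-en-1-yl]oxy}trimethylsilane | BrCC1=C(O[Si](C)(C)C)CC[C@H]1C(=C)C[Si](C)(C)C
F2 | step 2 | (R)-4-benzyl-3-[(R)-3-methyl-2-({(R)-5-[3-(trimethylsilyl)prop-1-en-2-yl]-2-[(trimethylsilyl)oxy]cyclopent-1-en-1-yl}methyl)butanoyl]oxazolidin-2-one | O=C([C@@H](C(C)C)CC1=C(O[Si](C)(C)C)CC[C@H]1C(=C)C[Si](C)(C)C)N2[C@H](Cc3ccccc3)COC2=O
F3 | step 8 | (1R,5S,7R,8R)-guaia-3,10(14)-dien-8-ol | O[C@@H]1CC(=C)[C@@H]2CC=C(C)[C@H]2C[C@@H]1C(C)C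
F4 | step 8 | (1R,5S,7R,8R,10S)-10,14-epoxyguai-3-en-8-ol | O[C@@H]1C[C@@]3(CO3)[C@@H]2CC=C(C)[C@H]2C[C@@H]1C(C)C
F5 | step 8 | (1R,5S,7R,8R,10S)-guai-3-ene-8,10-diol | O[C@@H]1C[C@](C)(O)[C@@H]2CC=C(C)[C@H]2C[C@@H]1C(C)C
F6 | step 9 | (1R,3S,4R,5S,7R,8R,10S)-3,4-epoxy-10-hydroxyguaian-8-yl 3,4-dimethoxybenzoate | COc1ccc(C(=O)O[C@@H]2C[C@](C)(O)[C@@H]3C[C@@H]4O[C@]4(C)[C@H]3C[C@@H]2C(C)C)cc1OC
F7 | step 9 | (1R,3S,4S,5S,7R,8R,10S)-3,4,10-trihydroxyguaian-8-yl 3,4-dimethoxybenzoate | COc1ccc(C(=O)O[C@@H]2C[C@](C)(O)[C@@H]3C[C@H](O)[C@@](C)(O)[C@H]3C[C@@H]2C(C)C)cc1OC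
F8 | step 9 | (1R,3S,4S,5S,7R,8R,10S)-4,10-dihydroxy-3-(methanesulfonyloxy)guaian-8-yl 3,4-dimethoxybenzoate | COc1ccc(C(=O)O[C@@H]2C[C@](C)(O)[C@@H]3C[C@H](OS(C)(=O)=O)[C@@](C)(O)[C@H]3C[C@@H]2C(C)C)cc1OC
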